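# Proposed synthesis of 5,7-dihydroxy-2-(4-hydroxyphenyl)-3,6,8-trimethoxy-4H-chromen-4-one (15) by squarate ring expansion onto a 4-pyranone

## The problem

Target 15 is a flavone: a 4H-chromen-4-one whose ring C carries a 4-hydroxyphenyl group (ring B) at C2 and a methoxy group at C3, and is fused through C4a and C8a to a fully substituted benzene ring A. Ring A bears oxygen on C5, C6, C7 and C8 in the alternating order OH, OMe, OH, OMe. The task is therefore regiochemical: three of six oxygens must end as methyl ethers and three as phenols, and O6 must be told apart from O7 although the two sit in nearly the same environment. There is no stereocentre, so nothing can be relayed and nothing can epimerise. The sensitive features are: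

- the γ-pyranone, which hydroxide or alkoxide can open at its β-carbons;
- the methyl ethers close to the chelating 5-hydroxyl, which strong Lewis acids attack;
- the electron-rich ring A, which oxidises to quinones in base and air.

A hexasubstituted benzene of this kind is hard to reach by stepwise substitution of an arene. The enabling feature is that C5–C8 form a contiguous C4O4 unit, the carbon–oxygen skeleton of a squaric ester, while C4a=C8a is also the α,β-double bond of the pyranone ring C. Ring A can therefore be grown on a preformed 2-aryl-3-methoxy-4-pyranone by forming only C4a–C5 and C8–C8a. C5 and C8 then emerge as hydroxyls that differ by chelation to the C4 carbonyl, which gives the handle for the O8 methyl group.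

## Retrosynthesis

**15 from 14.** The O7–isopropyl and O4′–isopropyl bonds are cut. Isopropyl is chosen for both positions because BCl3 removes secondary alkyl aryl ethers while methyl ethers stay, and because the O7 isopropyl comes with the commercial squarate. Benzyl ethers and hydrogenolysis would be milder but would need a squarate that has to be made first. The forward step must leave the 3-, 6- and 8-methoxy groups untouched.

**14 from 13.** The O8–CH3 bond is cut. In 13 the two hydroxyls differ: 5-OH is hydrogen-bonded to the C4 carbonyl, 8-OH is not. A mild Williamson methylation should therefore take O8 alone, with no further protecting group.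

**13 from 10 (key disconnection).** The C8–C8a bond is cut, and the C5–C8 unit is folded back into a cyclobutenone with C5 as the carbinol carbon and C8 as the carbonyl carbon. This removes ring A and all four of its oxygens in one operation and leaves a 4-pyranone carrying a four-membered ring. The opposite mode (cyclobutenone on the pyranone carbon next to the ring oxygen, closure at C4a–C5) would need a nucleophile at the wrong pyranone position. In 10 the only CH carbon beside the point of attachment is pyranone C6, so the site of closure is unambiguous. The forward step must open the ring with the hydroxyl turning outward and close onto a weakly aromatic pyranone.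

**10 from 9.** The C3–OMe bond of the cyclobutenone (the future C6–OMe) is cut, leading back to the symmetrical diisopropoxy adduct 9. A mixed methyl isopropyl squarate would not help, because its two carbonyls are almost equally reactive and both regioisomeric adducts would form. After addition the two alkoxy groups are electronically distinct: the one on C3 is part of a vinylogous ester, the one on C2 is a plain enol ether. The forward reaction must exchange only the former without disturbing the tertiary carbinol.

**9 from 6 and 7.** The bond between pyranone C5 (the future C4a) and the carbinol carbon is cut. This calls for the pyranon-5-yl nucleophile 8 and commercial diisopropyl squarate 7. The nucleophile must be made and used cold, because a metal on C5 stands anti to the ring oxygen on C6.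

**6 from 5, 5 from 3 and 4, 3 from 2, 2 from 1.** The C5–I bond, the C2–aryl bond (Suzuki coupling with boronic acid 4), the O-methyl bond and the C2–Br bond are cut in turn, back to 3-hydroxy-4H-pyran-4-one 1. The enolic hydroxyl of 1 directs bromination to C2, and the 3-methoxy group of the target is in place from the second step.

## Roads not taken

**Alternative 1:** Carbonylative Sonogashira union. The cut is at C4a–C4 and C4–C3: aryl iodide A2 and alkyne A3 are joined with insertion of a carbonyl carbon under Pd(PPh3)4 and CuI to give alkynone A1; no ring closes in that step.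

- Merits: the union is convergent, and ring A enters as a mirror-symmetric benzene. The O6/O7 question that costs the chosen plan its exchange step does not arise; in this respect the alternative is better.
- Weak points: A2 is a hexasubstituted, electron-rich iodide flanked by two benzyloxy groups. Oxidative addition and acyl formation should be slow, and direct non-carbonylative coupling should compete. A2 is not an article of commerce and needs several steps of its own. A1 has no oxygen at C3, so after ring C is closed the 3-methoxy group must still be installed by a separate oxidation and methylation.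
- Comparison: the chosen plan carries the 3-methoxy group from the second step and takes every ring A oxygen from a purchased squarate, and its sequence is shorter.

**Alternative 2:** Auwers ring expansion. Aurone dibromide A5 is treated with ethanolic KOH; the five-membered ring opens at the brominated ketal carbon and the phenoxide displaces the benzylic bromide, forming O1–C2 and C3–O and giving flavonol A4.

- Merits: the C3 oxygen arrives as a free hydroxyl that can be methylated in the presence of three benzyl ethers. One hydrogenolysis then ends the synthesis, and ring A is again symmetric. That end game uses only classical reactions and is more secure than the alkoxy exchange of the chosen plan.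
- Weak points: the ring expansion is capricious for aurones with oxygen ortho to the ketone, where debromination back to the aurone and solvolysis compete. Strong hydroxide is required. Bromination may also touch ring B. The penta-oxygenated precursor of A5 needs a long preparation.
- Comparison: the chosen plan offers a neutral key step and a shorter path from commercial materials.

**Alternative 3:** Thermal annulation of a phloroglucinol with a β-ketoester. Triol A6 and ketoester A7 are heated neat; C-acylation forms C4–C4a and cyclodehydration forms O1–C2, giving flavone A8, which needs only debenzylation.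

- Merits: on paper this is the shortest route. The symmetry of A6 removes every regiochemical question, and no protecting group is needed on ring A. In step count and in the O6/O7 issue it is better than the chosen plan.
- Weak points: such condensations run well above 200 °C. The single free position of A6 is flanked by two hydroxyls. Coumarin formation by initial transesterification competes. The benzyl ether may not survive hot phenols. A6 is an air-sensitive, non-commercial pentaoxygenated benzene whose own synthesis would take about as many steps as the whole ring A construction here.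
- Comparison: the chosen plan has a pericyclic, neutral ring formation at about 130 °C and building blocks that can be bought.

Key step: step 7

## Route

Assumption: 3-hydroxy-4H-pyran-4-one, diisopropyl squarate and 4-(propan-2-yloxy)phenylboronic acid are purchased; ring B is carried as its isopropyl ether so that one BCl3 treatment removes both protecting groups at the end.

Step 1
Reactants: 1 3-hydroxy-4H-pyran-4-one
Product: 2 2-bromo-3-hydroxy-4H-pyran-4-one
Conditions: NBS (1.05 equiv), MeCN, 0 °C → rt
Reagents that add atoms: N-bromosuccinimide, O=C1CCC(=O)N1Br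
Why: Electrophilic bromination of the enolic 3-hydroxypyranone should occur at C2, the enol β-carbon ortho to the hydroxyl, as with related hydroxypyranones; one equivalent at low temperature limits 2,6-dibromination.

Step 2
Reactants: 2 2-bromo-3-hydroxy-4H-pyran-4-one
Product: 3 2-bromo-3-methoxy-4H-pyran-4-one
Conditions: MeI, K2CO3, acetone, 50 °C
Reagents that add atoms: iodomethane, CI
Why: Williamson O-methylation of the acidic enolic hydroxyl; it fixes the future 3-methoxy group and removes the acidic proton before the coupling.

Step 3
Reactants: 3 2-bromo-3-methoxy-4H-pyran-4-one; 4 4-(propan-2-yloxy)phenylboronic acid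
Product: 5 3-methoxy-2-[4-(propan-2-yloxy)phenyl]-4H-pyran-4-one
Conditions: Pd(PPh3)4 (5 mol %), K2CO3, DME/H2O, 85 °C
Reagents that add atoms: none
Why: Suzuki–Miyaura coupling; the C2 bromide is a vinylogous acyl bromide and should undergo oxidative addition readily, and the carbonate base is mild enough for the pyranone.

Step 4
Reactants: 5 3-methoxy-2-[4-(propan-2-yloxy)phenyl]-4H-pyran-4-one
Product: 6 5-iodo-3-methoxy-2-[4-(propan-2-yloxy)phenyl]-4H-pyran-4-one
Conditions: I2, (NH4)2Ce(NO3)6, MeCN, 60 °C
Reagents that add atoms: iodine, II
Why: Oxidative electrophilic iodination at C5, the α-carbon of the vinylogous ester and the only nucleophilic ring carbon left; the same reagent pair iodinates flavones at the corresponding C3 position, and ring B is deactivated by conjugation with the pyranone.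

Step 5
Reactants: 6 5-iodo-3-methoxy-2-[4-(propan-2-yloxy)phenyl]-4H-pyran-4-one; 7 diisopropyl squarate (3,4-bis(propan-2-yloxy)cyclobut-3-ene-1,2-dione)
Product: 9 4-hydroxy-4-{5-methoxy-4-oxo-6-[4-(propan-2-yloxy)phenyl]-4H-pyran-3-yl}-2,3-bis(propan-2-yloxy)cyclobut-2-en-1-one (racemic), via pyranonylmagnesium chloride 8 (not isolated)
Conditions: iPrMgCl·LiCl, THF, −78 °C; then 7, −78 → −40 °C; aq. NH4Cl
Reagents that add atoms: none
Why: Iodine–magnesium exchange at an sp2 carbon activated by the neighbouring carbonyl should be fast at −78 °C, cold enough to hold back β-elimination of the ring oxygen; 1,2-addition of alkenyl and aryl Grignard reagents to one carbonyl of a squaric ester is the standard entry to 4-hydroxycyclobutenones, and the new carbinol centre is racemic and later destroyed.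

Step 6
Reactants: 9 4-hydroxy-4-{5-methoxy-4-oxo-6-[4-(propan-2-yloxy)phenyl]-4H-pyran-3-yl}-2,3-bis(propan-2-yloxy)cyclobut-2-en-1-one (racemic)
Product: 10 4-hydroxy-3-methoxy-4-{5-methoxy-4-oxo-6-[4-(propan-2-yloxy)phenyl]-4H-pyran-3-yl}-2-(propan-2-yloxy)cyclobut-2-en-1-one (racemic)
Conditions: Mg(OMe)2 (0.3 equiv), MeOH, 0 °C → rt
Reagents that add atoms: methanol, CO
Why: Proposed new method: methoxide should add in conjugate fashion to C3, the β-carbon of the cyclobutenone vinylogous ester, and the adduct should expel isopropoxide, whereas C2 is an α-carbon with no addition–elimination pathway, so only the β-alkoxy group exchanges and methanol as solvent drives the equilibrium; the closest known reactions are the base-catalysed transesterification of squaric esters and alkoxy exchange at other vinylogous esters, and the protic medium with a magnesium counter-ion is chosen to keep the tertiary alkoxide from triggering anionic ring opening.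

Step 7
Reactants: 10 4-hydroxy-3-methoxy-4-{5-methoxy-4-oxo-6-[4-(propan-2-yloxy)phenyl]-4H-pyran-3-yl}-2-(propan-2-yloxy)cyclobut-2-en-1-one (racemic)
Product: 13 5,8-dihydroxy-3,6-dimethoxy-7-(propan-2-yloxy)-2-[4-(propan-2-yloxy)phenyl]-4H-chromen-4-one, via dienylketene 11 (not isolated), via 8aH-dienone tautomer 12 (not isolated)
Conditions: p-xylene (0.02 M, degassed), 130 °C, Ar
Reagents that add atoms: none
Why: Heating should open the cyclobutenone by conrotatory 4π electrocyclic cleavage of its C1–C4 bond to dienylketene 11. The hydroxyl, a donor, rotates outward and the acceptor pyranonyl group inward, so the pyranone ends cis to the ketene. A hydrogen bond between the enol hydroxyl and the pyranone carbonyl should hold the ring so that its C6–H carbon, not its carbonyl, faces the ketene. Thermal disrotatory 6π electrocyclisation then joins the ketene carbon to pyranone C6, forming C8–C8a and closing ring A as a six-membered carbocycle in dienone 12. Shift of the 8a-hydrogen to the C8 oxygen aromatises 12 to hydroquinone 13. The closest known reaction is the Moore rearrangement of squarate-derived 4-aryl- and 4-alkenyl-4-hydroxycyclobutenones to hydroquinones. No stereocentre is created: the racemic carbinol centre of 10 is destroyed and C8a of 12 is transient. The step needs torquoselectivity and a single site of closure, secured by the hydroxyl donor and by C6 being the only CH carbon beside the point of attachment, while the C6 methoxy and C7 isopropoxy positions are already fixed in 10 and oxygen is excluded to keep 13 from oxidising to the quinone.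

Step 8
Reactants: 13 5,8-dihydroxy-3,6-dimethoxy-7-(propan-2-yloxy)-2-[4-(propan-2-yloxy)phenyl]-4H-chromen-4-one
Product: 14 5-hydroxy-3,6,8-trimethoxy-7-(propan-2-yloxy)-2-[4-(propan-2-yloxy)phenyl]-4H-chromen-4-one
Conditions: MeI (1.1 equiv), K2CO3, acetone, rt, Ar
Reagents that add atoms: iodomethane, CI
Why: Williamson methylation of the free 8-hydroxyl; the 5-hydroxyl is held in a hydrogen-bonded chelate with the C4 carbonyl and is much less nucleophilic, the usual reason 5-hydroxyls of flavones stay unalkylated under mild conditions.

Step 9
Reactants: 14 5-hydroxy-3,6,8-trimethoxy-7-(propan-2-yloxy)-2-[4-(propan-2-yloxy)phenyl]-4H-chromen-4-one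
Product: 15 5,7-dihydroxy-2-(4-hydroxyphenyl)-3,6,8-trimethoxy-4H-chromen-4-one
Conditions: BCl3, CH2Cl2, −78 → 0 °C; then H2O
Reagents that add atoms: none
Why: Lewis-acid dealkylation; BCl3 cleaves secondary isopropyl aryl ethers at low temperature by an ionisation-type pathway closed to methyl ethers, so both isopropyl groups should leave as 2-chloropropane while the three methoxy groups stay, and aqueous work-up hydrolyses the borate esters and the boron chelate at O5/O4.

## Compound list

1 | 3-hydroxy-4H-pyran-4-one | O=c1ccocc1O | starting material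
2 | 2-bromo-3-hydroxy-4H-pyran-4-one | O=c1ccoc(Br)c1O | intermediate
3 | 2-bromo-3-methoxy-4H-pyran-4-one | COc1c(Br)occc1=O | intermediate
4 | 4-(propan-2-yloxy)phenylboronic acid | CC(C)Oc1ccc(B(O)O)cc1 | starting material
5 | 3-methoxy-2-[4-(propan-2-yloxy)phenyl]-4H-pyran-4-one | COc1c(-c2ccc(OC(C)C)cc2)occc1=O | intermediate
6 | 5-iodo-3-methoxy-2-[4-(propan-2-yloxy)phenyl]-4H-pyran-4-one | COc1c(-c2ccc(OC(C)C)cc2)occ(I)c1=O | intermediate
7 | diisopropyl squarate (3,4-bis(propan-2-yloxy)cyclobut-3-ene-1,2-dione) | CC(C)OC1=C(OC(C)C)C(=O)C1=O | starting material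
8 | chloro{5-methoxy-4-oxo-6-[4-(propan-2-yloxy)phenyl]-4H-pyran-3-yl}magnesium (LiCl complex) | COc1c(-c2ccc(OC(C)C)cc2)occ([Mg]Cl)c1=O | intermediate
9 | 4-hydroxy-4-{5-methoxy-4-oxo-6-[4-(propan-2-yloxy)phenyl]-4H-pyran-3-yl}-2,3-bis(propan-2-yloxy)cyclobut-2-en-1-one (racemic) | O=C1C(OC(C)C)=C(OC(C)C)C1(O)c1coc(-c2ccc(OC(C)C)cc2)c(OC)c1=O | intermediate
10 | 4-hydroxy-3-methoxy-4-{5-methoxy-4-oxo-6-[4-(propan-2-yloxy)phenyl]-4H-pyran-3-yl}-2-(propan-2-yloxy)cyclobut-2-en-1-one (racemic) | O=C1C(OC(C)C)=C(OC)C1(O)c1coc(-c2ccc(OC(C)C)cc2)c(OC)c1=O | intermediate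
11 | (3Z)-4-hydroxy-3-methoxy-4-{5-methoxy-4-oxo-6-[4-(propan-2-yloxy)phenyl]-4H-pyran-3-yl}-2-(propan-2-yloxy)buta-1,3-dien-1-one (dienylketene) | O=C=C(OC(C)C)/C(OC)=C(/O)c1coc(-c2ccc(OC(C)C)cc2)c(OC)c1=O | intermediate
12 | 5-hydroxy-3,6-dimethoxy-7-(propan-2-yloxy)-2-[4-(propan-2-yloxy)phenyl]-8aH-chromene-4,8-dione (racemic at C8a) | O=C1C(OC(C)C)=C(OC)C(O)=C2C(=O)C(OC)=C(c3ccc(OC(C)C)cc3)OC12 | intermediate
13 | 5,8-dihydroxy-3,6-dimethoxy-7-(propan-2-yloxy)-2-[4-(propan-2-yloxy)phenyl]-4H-chromen-4-one | COc1c(OC(C)C)c(O)c2oc(-c3ccc(OC(C)C)cc3)c(OC)c(=O)c2c1O | intermediate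
14 | 5-hydroxy-3,6,8-trimethoxy-7-(propan-2-yloxy)-2-[4-(propan-2-yloxy)phenyl]-4H-chromen-4-one | COc1c(OC(C)C)c(OC)c2oc(-c3ccc(OC(C)C)cc3)c(OC)c(=O)c2c1O | intermediate
15 | 5,7-dihydroxy-2-(4-hydroxyphenyl)-3,6,8-trimethoxy-4H-chromen-4-one | COc1c(O)c(OC)c2oc(-c3ccc(O)cc3)c(OC)c(=O)c2c1O | target

## Step count and least certain steps

Total: 9 steps. Longest linear sequence: 9 steps (1 to 15); 4 and 7 are purchased.

**Step 6 (alkoxy exchange).** Three things may go wrong. The tertiary alkoxide may trigger anionic electrocyclic opening of the four-membered ring, with methanol capturing the ketene. Conjugate addition may be sluggish, because C3 is a doubly donor-substituted enone carbon. Methoxide may attack the pyranone at C6. The fallback uses only known flavonoid chemistry and differentiates O6 from O7 late: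

- It sets out from 9, which is thermolysed as in step 7 to 5,8-dihydroxy-3-methoxy-6,7-bis(propan-2-yloxy)-2-[4-(propan-2-yloxy)phenyl]-4H-chromen-4-one F1.
- Selective methylation of the non-chelated 8-hydroxyl (MeI, K2CO3) gives 5-hydroxy-3,8-dimethoxy-6,7-bis(propan-2-yloxy)-2-[4-(propan-2-yloxy)phenyl]-4H-chromen-4-one F2.
- BCl3 removes all three isopropyl groups to give 5,6,7-trihydroxy-2-(4-hydroxyphenyl)-3,8-dimethoxy-4H-chromen-4-one F3.
- The two most acidic hydroxyls, at C7 and C4′, are benzylated (BnBr, K2CO3, DMF) to 7-(benzyloxy)-2-[4-(benzyloxy)phenyl]-5,6-dihydroxy-3,8-dimethoxy-4H-chromen-4-one F4.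
- The 6-hydroxyl is methylated beside the chelated 5-hydroxyl to 7-(benzyloxy)-2-[4-(benzyloxy)phenyl]-5-hydroxy-3,6,8-trimethoxy-4H-chromen-4-one F5.
- Hydrogenolysis (H2, Pd/C) returns to the route at 15.

The price is two more steps.

**Step 7 (key step).** Closure onto the electron-poor, weakly aromatic pyranone carbon may be slow, so that the ketene is consumed by intermolecular addition of a free hydroxyl or by traces of water. The hydroquinone may also oxidise in air to the 5,8-quinone. The fallback changes the substrate rather than the temperature: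

- 10 is silylated (TMSOTf, 2,6-lutidine) to 3-methoxy-4-{5-methoxy-4-oxo-6-[4-(propan-2-yloxy)phenyl]-4H-pyran-3-yl}-2-(propan-2-yloxy)-4-[(trimethylsilyl)oxy]cyclobut-2-en-1-one F6, which has no free hydroxyl to trap a ketene.
- Thermolysis should give the mono-protected, less oxidisable 8-hydroxy-3,6-dimethoxy-7-(propan-2-yloxy)-2-[4-(propan-2-yloxy)phenyl]-5-[(trimethylsilyl)oxy]-4H-chromen-4-one F7.
- Dilute aqueous HCl in THF removes the silyl group, and the route is rejoined at 13.

**Step 5 (pyranonyl nucleophile).** The magnesiated pyranone 8 may fragment by anti β-elimination of the ring oxygen, opening to an alkynyl ketone. The exchange reagent may also add to the pyranone before exchange is complete. The fallback replaces the Grignard reagent by a more covalent organozinc species: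

- Zinc dust and LiCl in THF should insert into 6 to give iodo{5-methoxy-4-oxo-6-[4-(propan-2-yloxy)phenyl]-4H-pyran-3-yl}zinc F8.
- MgCl2-promoted 1,2-addition of F8 to 7 returns to the route at 9.

**Step 4 (iodination).** Halogenation may spill over to ring B ortho to the isopropoxy group, or the cerium oxidant may damage the electron-rich arene. The fallback places the C5 halogen before ring B is attached:

- 3 is treated with Br2 and then Et3N (addition–elimination) to give 2,5-dibromo-3-methoxy-4H-pyran-4-one F9.
- Site-selective Suzuki coupling with 4 at the more electrophilic β-bromide on C2 gives 5-bromo-3-methoxy-2-[4-(propan-2-yloxy)phenyl]-4H-pyran-4-one F10.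
- Copper-catalysed halogen exchange (NaI, CuI, N,N′-dimethylethylenediamine, dioxane, 110 °C) returns to the route at 6.

## Further compounds

F1 | step 6 | 5,8-dihydroxy-3-methoxy-6,7-bis(propan-2-yloxy)-2-[4-(propan-2-yloxy)phenyl]-4H-chromen-4-one | COc1c(-c2ccc(OC(C)C)cc2)oc2c(O)c(OC(C)C)c(OC(C)C)c(O)c2c1=O
F2 | step 6 | 5-hydroxy-3,8-dimethoxy-6,7-bis(propan-2-yloxy)-2-[4-(propan-2-yloxy)phenyl]-4H-chromen-4-one | COc1c(-c2ccc(OC(C)C)cc2)oc2c(OC)c(OC(C)C)c(OC(C)C)c(O)c2c1=O
F3 | step 6 | 5,6,7-trihydroxy-2-(4-hydroxyphenyl)-3,8-dimethoxy-4H-chromen-4-one | COc1c(-c2ccc(O)cc2)oc2c(OC)c(O)c(O)c(O)c2c1=O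
F4 | step 6 | 7-(benzyloxy)-2-[4-(benzyloxy)phenyl]-5,6-dihydroxy-3,8-dimethoxy-4H-chromen-4-one | COc1c(-c2ccc(OCc3ccccc3)cc2)oc2c(OC)c(OCc3ccccc3)c(O)c(O)c2c1=O
F5 | step 6 | 7-(benzyloxy)-2-[4-(benzyloxy)phenyl]-5-hydroxy-3,6,8-trimethoxy-4H-chromen-4-one | COc1c(-c2ccc(OCc3ccccc3)cc2)oc2c(OC)c(OCc3ccccc3)c(OC)c(O)c2c1=O
F6 | step 7 | 3-methoxy-4-{5-methoxy-4-oxo-6-[4-(propan-2-yloxy)phenyl]-4H-pyran-3-yl}-2-(propan-2-yloxy)-4-[(trimethylsilyl)oxy]cyclobut-2-en-1-one (racemic) | O=C1C(OC(C)C)=C(OC)C1(O[Si](C)(C)C)c1coc(-c2ccc(OC(C)C)cc2)c(OC)c1=O
F7 | step 7 | 8-hydroxy-3,6-dimethoxy-7-(propan-2-yloxy)-2-[4-(propan-2-yloxy)phenyl]-5-[(trimethylsilyl)oxy]-4H-chromen-4-one | COc1c(OC(C)C)c(O)c2oc(-c3ccc(OC(C)C)cc3)c(OC)c(=O)c2c1O[Si](C)(C)C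
F8 | step 5 | iodo{5-methoxy-4-oxo-6-[4-(propan-2-yloxy)phenyl]-4H-pyran-3-yl}zinc | COc1c(-c2ccc(OC(C)C)cc2)occ([Zn]I)c1=O
F9 | step 4 | 2,5-dibromo-3-methoxy-4H-pyran-4-one | COc1c(Br)occ(Br)c1=O
F10 | step 4 | 5-bromo-3-methoxy-2-[4-(propan-2-yloxy)phenyl]-4H-pyran-4-one | COc1c(-c2ccc(OC(C)C)cc2)occ(Br)c1=O
A1 | alternative 1 | 3-[4-(benzyloxy)phenyl]-1-[2,4,6-tris(benzyloxy)-3,5-dimethoxyphenyl]prop-2-yn-1-one | O=C(C#Cc1ccc(OCc2ccccc2)cc1)c1c(OCc2ccccc2)c(OC)c(OCc2ccccc2)c(OC)c1OCc1ccccc1
A2 | alternative 1 | 1,3,5-tris(benzyloxy)-2-iodo-4,6-dimethoxybenzene | COc1c(OCc2ccccc2)c(I)c(OCc2ccccc2)c(OC)c1OCc1ccccc1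
A3 | alternative 1 | 1-(benzyloxy)-4-ethynylbenzene | C#Cc1ccc(OCc2ccccc2)cc1
A4 | alternative 2 | 5,7-bis(benzyloxy)-2-[4-(benzyloxy)phenyl]-3-hydroxy-6,8-dimethoxy-4H-chromen-4-one | COc1c(OCc2ccccc2)c(OC)c2oc(-c3ccc(OCc4ccccc4)cc3)c(O)c(=O)c2c1OCc1ccccc1
A5 | alternative 2 | 4,6-bis(benzyloxy)-2-bromo-2-{[4-(benzyloxy)phenyl](bromo)methyl}-5,7-dimethoxy-1-benzofuran-3(2H)-one (mixture of stereoisomers) | COc1c(OCc2ccccc2)c(OC)c2OC(Br)(C(Br)c3ccc(OCc4ccccc4)cc3)C(=O)c2c1OCc1ccccc1
A6 | alternative 3 | 2,4-dimethoxybenzene-1,3,5-triol | COc1c(O)cc(O)c(OC)c1O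
A7 | alternative 3 | ethyl 3-[4-(benzyloxy)phenyl]-2-methoxy-3-oxopropanoate (racemic) | CCOC(=O)C(OC)C(=O)c1ccc(OCc2ccccc2)cc1
A8 | alternative 3 | 2-[4-(benzyloxy)phenyl]-5,7-dihydroxy-3,6,8-trimethoxy-4H-chromen-4-one | COc1c(O)c(OC)c2oc(-c3ccc(OCc4ccccc4)cc3)c(OC)c(=O)c2c1O
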